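**Plan**

- Retrosynthesis: the tether enal C=C is traced back to a β-hydroxy aldehyde, whose C2–C3 bond joins two identical C12 aldehyde halves by self-aldol condensation. Then both N1–C6 ring bonds are cut, unfolding each piperidine to a 2-(1-aminoethyl)-5-alkylfuran. Last come the C–CH3 bond at the amine carbon, the furan–CHO bond and the furan–chain bond.
- Enabling feature (ring locants used throughout: N1, C2 methyl, C3 oxygen, C6 tether): in each ring N1 lies between C6 and C2, and C2 is adjacent to the oxygenated C3. Furan C2, C3, C4, C5 map onto ring C3, C4, C5, C6 when the furan is oxidised and reclosed through nitrogen.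
- Forward order: furan is alkylated, formylated and converted into the (S)-sulfonamide. The chain end is hydroformylated and two molecules are joined by aldol condensation, so the tether is complete before any ring exists. The enal is stored as a saturated 1,3-diol, both rings then form in one operation, and the enal is restored at the end by oxidation and dehydration.
- Stereochemistry: C2 of each ring comes from the (R)-tert-butanesulfinyl auxiliary. C6 and C3 are set by substrate control from C2 (two hydride additions anti to the pseudoaxial methyl). The E enal is the thermodynamic isomer.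

Key step: step 9

Remark: the two carbons of the central 1,3-diol unit (tetradecane C2 and C3 in 14, 15–23) are transient stereocentres, carried without defined configuration and written so, since step 14 destroys both; the hemiaminal carbons of 17 are epimerisable and are drawn with hydroxyl trans to the C2 methyl; tosyl = 4-methylbenzenesulfonyl.

**Step 1**
Reactants: 1 furan; 2 11-bromoundec-1-ene
Product: 4 2-(undec-10-en-1-yl)furan, via 2-furyllithium 3 (not isolated)
Conditions: n-BuLi, THF, −78 → 0 °C (furan in excess); then 2, 0 °C → rt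
Reagents that add atoms: none
Why: α-lithiation of furan followed by SN2 alkylation of the furyllithium with a primary bromide is a standard entry to 2-alkylfurans, and the terminal alkene is inert to both operations.

**Step 2**
Reactants: 4 2-(undec-10-en-1-yl)furan
Product: 6 5-(undec-10-en-1-yl)furan-2-carbaldehyde, via 5-lithiofuran 5 (not isolated)
Conditions: n-BuLi, THF, 0 °C → rt; then DMF, −78 °C → rt; H2O
Reagents that add atoms: N,N-dimethylformamide, CN(C)C=O
Why: the free α-position (C5) of a 2-alkylfuran is the most acidic C–H and is lithiated selectively, and formylation of the aryllithium with DMF gives the 5-alkylfurfural.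

**Step 3**
Reactants: 6 5-(undec-10-en-1-yl)furan-2-carbaldehyde; 7 (R)-2-methylpropane-2-sulfinamide
Product: 8 (R)-2-methyl-N-[(E)-(5-(undec-10-en-1-yl)furan-2-yl)methylidene]propane-2-sulfinamide
Conditions: Ti(OEt)4, THF, rt
Reagents that add atoms: none
Why: titanium-alkoxide-mediated condensation of an aldehyde with tert-butanesulfinamide gives the E N-sulfinyl aldimine and leaves the sulfur stereocentre untouched.

**Step 4**
Reactants: 8 (R)-2-methyl-N-[(E)-(5-(undec-10-en-1-yl)furan-2-yl)methylidene]propane-2-sulfinamide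
Product: 9 (R)-2-methyl-N-[(1S)-1-(5-(undec-10-en-1-yl)furan-2-yl)ethyl]propane-2-sulfinamide
Conditions: MeMgBr (Et2O solution), CH2Cl2, −48 °C → rt; aqueous work-up
Reagents that add atoms: methylmagnesium bromide, C[Mg]Br
Why: Grignard 1,2-addition to the N-sulfinyl aldimine in a non-coordinating solvent should pass through a six-membered chair with magnesium bound to the sulfinyl oxygen and tert-butyl equatorial, delivering methyl to the Si face of the imine carbon and so setting the (S) amine carbon from (R) sulfur; the minor epimer is a diastereomer here and can be removed.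

**Step 5**
Reactants: 9 (R)-2-methyl-N-[(1S)-1-(5-(undec-10-en-1-yl)furan-2-yl)ethyl]propane-2-sulfinamide
Product: 11 4-methyl-N-[(1S)-1-(5-(undec-10-en-1-yl)furan-2-yl)ethyl]benzenesulfonamide, via amine hydrochloride 10 (not isolated)
Conditions: HCl (4 M in dioxane), MeOH, 0 °C → rt; evaporate; then TsCl, Et3N, CH2Cl2, 0 °C → rt
Reagents that add atoms: 4-methylbenzenesulfonyl chloride, Cc1ccc(cc1)S(Cl)(=O)=O
Why: acid methanolysis cleaves the N–S bond of the sulfinamide (sulfinyl transfer to methanol) without touching the C–N stereocentre, and N-sulfonylation of the primary amine installs the sulfonamide N–H that the ring expansion needs.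

**Step 6**
Reactants: 11 4-methyl-N-[(1S)-1-(5-(undec-10-en-1-yl)furan-2-yl)ethyl]benzenesulfonamide
Product: 12 4-methyl-N-[(1S)-1-(5-(12-oxododecyl)furan-2-yl)ethyl]benzenesulfonamide
Conditions: Rh(acac)(CO)2 (cat.), BiPhePhos (cat.), CO/H2 (1:1, 10 bar), toluene, 70 °C
Reagents that add atoms: carbon monoxide, [C-]#[O+]
Why: rhodium–bisphosphite hydroformylation of a terminal alkene is strongly linear-selective, so one carbon is added at the chain terminus as the aldehyde while furan and sulfonamide are spectators.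

**Step 7**
Reactants: 12 4-methyl-N-[(1S)-1-(5-(12-oxododecyl)furan-2-yl)ethyl]benzenesulfonamide (two molecules combine)
Product: 13 (E)-14-{5-[(1S)-1-(tosylamino)ethyl]furan-2-yl}-2-(10-{5-[(1S)-1-(tosylamino)ethyl]furan-2-yl}decyl)tetradec-2-enal
Conditions: pyrrolidine (cat.), PhCO2H (cat.), toluene, rt
Reagents that add atoms: none
Why: amine/acid-catalysed aldol self-condensation of a linear aldehyde (enamine addition to a second aldehyde, then dehydration) gives the 2-alkyl-2-enal, and the E isomer required by the target is the thermodynamic one.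

**Step 8**
Reactants: 13 (E)-14-{5-[(1S)-1-(tosylamino)ethyl]furan-2-yl}-2-(10-{5-[(1S)-1-(tosylamino)ethyl]furan-2-yl}decyl)tetradec-2-enal
Product: 15 14-{5-[(1S)-1-(tosylamino)ethyl]furan-2-yl}-2-(10-{5-[(1S)-1-(tosylamino)ethyl]furan-2-yl}decyl)tetradecane-1,3-diol, via cyclic alkylborane 14 (not isolated)
Conditions: BH3·THF (excess), THF, 0 °C → rt; then aq. NaOH, H2O2, 0 °C → rt
Reagents that add atoms: hydrogen peroxide, OO
Why: borane reduces the aldehyde and the resulting allyloxyborane undergoes hydroboration with boron on the less substituted alkene carbon, so oxidation gives the 1,3-diol (carbonyl reduction plus hydroboration–oxidation); syn addition to the E alkene fixes only the relative configuration of the two transient centres, which is immaterial.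

**Step 9**
Reactants: 15 14-{5-[(1S)-1-(tosylamino)ethyl]furan-2-yl}-2-(10-{5-[(1S)-1-(tosylamino)ethyl]furan-2-yl}decyl)tetradecane-1,3-diol
Product: 17 14-[(2S,6S)-6-hydroxy-2-methyl-3-oxo-1-tosyl-3,6-dihydro-2H-pyridin-6-yl]-2-{10-[(2S,6S)-6-hydroxy-2-methyl-3-oxo-1-tosyl-3,6-dihydro-2H-pyridin-6-yl]decyl}tetradecane-1,3-diol, via bis(cis-enedione) 16 (not isolated)
Conditions: mCPBA (2.4 equiv), CH2Cl2, 0 °C → rt
Reagents that add atoms: 3-chloroperoxybenzoic acid, OOC(=O)c1cccc(Cl)c1
Why: The peracid oxidises each electron-rich 2,5-dialkylfuran (epoxidation at the ring C=C next to oxygen, then ring opening) to a cis-enedione, and the sulfonamide nitrogen adds to the distal ketone to give the six-membered hemiaminal at both termini in the same flask. The closest known reaction type is the aza-Achmatowicz ring expansion of N-sulfonyl furfurylamines, including 5-alkyl-substituted furans. Each ring closes by 6-exo-trig attack of nitrogen on the C6 carbonyl, which forms N1–C6 and turns furan C2–C5 into ring C3–C6. The two new C6 hemiaminal centres are under thermodynamic control through reversible ring opening, biased by the C2 methyl that sits pseudoaxial to avoid A(1,3) strain with the sulfonyl group, and their configuration is of no consequence because C6 is planarised in step 10. The step needs chemoselective oxidation of the furans and retention of the cis enedione geometry until closure; the furans are the only electron-rich π systems (the enal has been stored as a saturated diol) and the cis geometry is inherited from the ring. The sulfonamide N–H is the only nucleophile placed for a six-membered ring, since the diol hydroxyls are too remote to compete.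

**Step 10**
Reactants: 17 14-[(2S,6S)-6-hydroxy-2-methyl-3-oxo-1-tosyl-3,6-dihydro-2H-pyridin-6-yl]-2-{10-[(2S,6S)-6-hydroxy-2-methyl-3-oxo-1-tosyl-3,6-dihydro-2H-pyridin-6-yl]decyl}tetradecane-1,3-diol
Product: 18 14-[(2S,6R)-2-methyl-3-oxo-1-tosyl-3,6-dihydro-2H-pyridin-6-yl]-2-{10-[(2S,6R)-2-methyl-3-oxo-1-tosyl-3,6-dihydro-2H-pyridin-6-yl]decyl}tetradecane-1,3-diol
Conditions: Et3SiH, BF3·OEt2 (excess), CH2Cl2, −78 → −30 °C
Reagents that add atoms: none
Why: Lewis-acid ionisation of the tertiary N-sulfonyl hemiaminal gives a flat, enone-conjugated N-sulfonyliminium ion that the silane reduces (ionic hydrogenation); hydride is expected to reach C6 from the face opposite the pseudoaxial C2 methyl, placing tether and methyl cis, both pseudoaxial and free of A(1,3) strain.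

**Step 11**
Reactants: 18 14-[(2S,6R)-2-methyl-3-oxo-1-tosyl-3,6-dihydro-2H-pyridin-6-yl]-2-{10-[(2S,6R)-2-methyl-3-oxo-1-tosyl-3,6-dihydro-2H-pyridin-6-yl]decyl}tetradecane-1,3-diol
Product: 19 14-[(2S,3S,6R)-3-hydroxy-2-methyl-1-tosyl-3,6-dihydro-2H-pyridin-6-yl]-2-{10-[(2S,3S,6R)-3-hydroxy-2-methyl-1-tosyl-3,6-dihydro-2H-pyridin-6-yl]decyl}tetradecane-1,3-diol
Conditions: NaBH4, CeCl3·7H2O, MeOH–CH2Cl2, −40 °C
Reagents that add atoms: none
Why: Luche 1,2-reduction of the enone, in which hydride should attack the C3 carbonyl anti to the pseudoaxial C2 methyl and C6 tether, so the new hydroxyl is cis to both.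

**Step 12**
Reactants: 19 14-[(2S,3S,6R)-3-hydroxy-2-methyl-1-tosyl-3,6-dihydro-2H-pyridin-6-yl]-2-{10-[(2S,3S,6R)-3-hydroxy-2-methyl-1-tosyl-3,6-dihydro-2H-pyridin-6-yl]decyl}tetradecane-1,3-diol
Product: 20 14-[(2S,3S,6R)-3-hydroxy-2-methyl-1-tosylpiperidin-6-yl]-2-{10-[(2S,3S,6R)-3-hydroxy-2-methyl-1-tosylpiperidin-6-yl]decyl}tetradecane-1,3-diol
Conditions: H2 (1 atm), PtO2, EtOAc, rt
Reagents that add atoms: none
Why: heterogeneous hydrogenation of the two cis-disubstituted ring alkenes creates no stereocentre, and platinum is chosen to limit allylic C–O and C–N hydrogenolysis.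

**Step 13**
Reactants: 20 14-[(2S,3S,6R)-3-hydroxy-2-methyl-1-tosylpiperidin-6-yl]-2-{10-[(2S,3S,6R)-3-hydroxy-2-methyl-1-tosylpiperidin-6-yl]decyl}tetradecane-1,3-diol
Product: 22 14-[(2S,3S,6R)-1-(tert-butoxycarbonyl)-3-hydroxy-2-methylpiperidin-6-yl]-2-{10-[(2S,3S,6R)-1-(tert-butoxycarbonyl)-3-hydroxy-2-methylpiperidin-6-yl]decyl}tetradecane-1,3-diol, via diamine tetraol 21 (not isolated)
Conditions: sodium naphthalenide (NaC10H8, preformed, excess), DME, −78 °C; MeOH quench; then Boc2O, Et3N, MeOH, 40 °C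
Reagents that add atoms: di-tert-butyl dicarbonate, CC(C)(C)OC(=O)OC(=O)OC(C)(C)C
Why: single-electron reduction of the arenesulfonamide cleaves the N–S bond (reductive desulfonylation) without touching C–O bonds or stereocentres, and Boc2O without an acyl-transfer catalyst should carbamoylate the freed secondary amines in preference to the hydroxyls.

**Step 14**
Reactants: 22 14-[(2S,3S,6R)-1-(tert-butoxycarbonyl)-3-hydroxy-2-methylpiperidin-6-yl]-2-{10-[(2S,3S,6R)-1-(tert-butoxycarbonyl)-3-hydroxy-2-methylpiperidin-6-yl]decyl}tetradecane-1,3-diol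
Product: 24 (E)-14-[(2S,3S,6R)-1-(tert-butoxycarbonyl)-3-hydroxy-2-methylpiperidin-6-yl]-2-{10-[(2S,3S,6R)-1-(tert-butoxycarbonyl)-3-hydroxy-2-methylpiperidin-6-yl]decyl}tetradec-2-enal, via β-hydroxy aldehyde 23 (not isolated)
Conditions: TEMPO (cat.), PhI(OAc)2, CH2Cl2, rt; aq. Na2S2O3 wash; then pyrrolidine (cat.), PhCO2H (cat.), CH2Cl2, rt
Reagents that add atoms: none
Why: oxoammonium (TEMPO) oxidation selects the single primary alcohol over the three secondary ones, and amine/acid-catalysed dehydration of the β-hydroxy aldehyde (second half of an aldol condensation) gives the thermodynamic E enal, erasing both transient stereocentres; any retro-aldol only regenerates the two identical aldehyde halves, which recombine to the same enal.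

**Step 15**
Reactants: 24 (E)-14-[(2S,3S,6R)-1-(tert-butoxycarbonyl)-3-hydroxy-2-methylpiperidin-6-yl]-2-{10-[(2S,3S,6R)-1-(tert-butoxycarbonyl)-3-hydroxy-2-methylpiperidin-6-yl]decyl}tetradec-2-enal
Product: 25 (E)-14-[(2S,3S,6R)-3-hydroxy-2-methylpiperidin-6-yl]-2-{10-[(2S,3S,6R)-3-hydroxy-2-methylpiperidin-6-yl]decyl}tetradec-2-enal (CNP0177491.1)
Conditions: TFA, CH2Cl2, 0 °C → rt; then aq. NaHCO3
Reagents that add atoms: none
Why: acidolysis of the tert-butyl carbamates (loss of 2-methylpropene and CO2) frees both secondary amines, while the enal, the hydroxyls and all stereocentres are untouched by brief acid treatment.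

**Compound list**

1 | furan | c1ccoc1 | starting material
2 | 11-bromoundec-1-ene | C=CCCCCCCCCCBr | starting material
3 | 2-furyllithium (not isolated) | [Li]c1ccco1 | intermediate
4 | 2-(undec-10-en-1-yl)furan | C=CCCCCCCCCCc1ccco1 | intermediate
5 | 5-(undec-10-en-1-yl)furan-2-yllithium (not isolated) | C=CCCCCCCCCCc1ccc([Li])o1 | intermediate
6 | 5-(undec-10-en-1-yl)furan-2-carbaldehyde | C=CCCCCCCCCCc1ccc(C=O)o1 | intermediate
7 | (R)-2-methylpropane-2-sulfinamide ((R)-tert-butanesulfinamide) | CC(C)(C)[S@@](=O)N | starting material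
8 | (R)-2-methyl-N-[(E)-(5-(undec-10-en-1-yl)furan-2-yl)methylidene]propane-2-sulfinamide | C=CCCCCCCCCCc1ccc(/C=N/[S@](=O)C(C)(C)C)o1 | intermediate
9 | (R)-2-methyl-N-[(1S)-1-(5-(undec-10-en-1-yl)furan-2-yl)ethyl]propane-2-sulfinamide | C=CCCCCCCCCCc1ccc([C@H](C)N[S@](=O)C(C)(C)C)o1 | intermediate
10 | (1S)-1-[5-(undec-10-en-1-yl)furan-2-yl]ethan-1-amine hydrochloride (not isolated) | C=CCCCCCCCCCc1ccc([C@H](C)N)o1.Cl | intermediate
11 | 4-methyl-N-[(1S)-1-(5-(undec-10-en-1-yl)furan-2-yl)ethyl]benzenesulfonamide | C=CCCCCCCCCCc1ccc([C@H](C)NS(=O)(=O)c2ccc(C)cc2)o1 | intermediate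
12 | 4-methyl-N-[(1S)-1-(5-(12-oxododecyl)furan-2-yl)ethyl]benzenesulfonamide | O=CCCCCCCCCCCCc1ccc([C@H](C)NS(=O)(=O)c2ccc(C)cc2)o1 | intermediate
13 | (E)-14-{5-[(1S)-1-(tosylamino)ethyl]furan-2-yl}-2-(10-{5-[(1S)-1-(tosylamino)ethyl]furan-2-yl}decyl)tetradec-2-enal | C[C@H](NS(=O)(=O)c1ccc(C)cc1)c1ccc(CCCCCCCCCCC/C=C(/C=O)CCCCCCCCCCc2ccc([C@H](C)NS(=O)(=O)c3ccc(C)cc3)o2)o1 | intermediate
14 | cyclic alkylborane (not isolated): 1,2-oxaborolane spanning the O–CH2–C2–C3 unit of the former enal, N–B bonds of the sulfonamides not drawn | C[C@H](NS(=O)(=O)c1ccc(C)cc1)c1ccc(CCCCCCCCCCCC2[BH]OCC2CCCCCCCCCCc2ccc([C@H](C)NS(=O)(=O)c3ccc(C)cc3)o2)o1 | intermediate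
15 | 14-{5-[(1S)-1-(tosylamino)ethyl]furan-2-yl}-2-(10-{5-[(1S)-1-(tosylamino)ethyl]furan-2-yl}decyl)tetradecane-1,3-diol | C[C@H](NS(=O)(=O)c1ccc(C)cc1)c1ccc(CCCCCCCCCCCC(O)C(CO)CCCCCCCCCCc2ccc([C@H](C)NS(=O)(=O)c3ccc(C)cc3)o2)o1 | intermediate
16 | bis(cis-enedione) (not isolated): both furans of 15 opened to TsNH–CH(CH3)–CO–CH=CH–CO– units of Z geometry | C[C@H](NS(=O)(=O)c1ccc(C)cc1)C(=O)/C=C\C(=O)CCCCCCCCCCCC(O)C(CO)CCCCCCCCCCC(=O)/C=C\C(=O)[C@H](C)NS(=O)(=O)c1ccc(C)cc1 | intermediate
17 | 14-[(2S,6S)-6-hydroxy-2-methyl-3-oxo-1-tosyl-3,6-dihydro-2H-pyridin-6-yl]-2-{10-[(2S,6S)-6-hydroxy-2-methyl-3-oxo-1-tosyl-3,6-dihydro-2H-pyridin-6-yl]decyl}tetradecane-1,3-diol | C[C@@H]1N(S(=O)(=O)c2ccc(C)cc2)[C@](O)(CCCCCCCCCCCC(O)C(CO)CCCCCCCCCC[C@]2(O)C=CC(=O)[C@H](C)N2S(=O)(=O)c2ccc(C)cc2)C=CC1=O | intermediate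
18 | 14-[(2S,6R)-2-methyl-3-oxo-1-tosyl-3,6-dihydro-2H-pyridin-6-yl]-2-{10-[(2S,6R)-2-methyl-3-oxo-1-tosyl-3,6-dihydro-2H-pyridin-6-yl]decyl}tetradecane-1,3-diol | C[C@@H]1N(S(=O)(=O)c2ccc(C)cc2)[C@H](CCCCCCCCCCCC(O)C(CO)CCCCCCCCCC[C@@H]2C=CC(=O)[C@H](C)N2S(=O)(=O)c2ccc(C)cc2)C=CC1=O | intermediate
19 | 14-[(2S,3S,6R)-3-hydroxy-2-methyl-1-tosyl-3,6-dihydro-2H-pyridin-6-yl]-2-{10-[(2S,3S,6R)-3-hydroxy-2-methyl-1-tosyl-3,6-dihydro-2H-pyridin-6-yl]decyl}tetradecane-1,3-diol | C[C@@H]1N(S(=O)(=O)c2ccc(C)cc2)[C@H](CCCCCCCCCCCC(O)C(CO)CCCCCCCCCC[C@@H]2C=C[C@H](O)[C@H](C)N2S(=O)(=O)c2ccc(C)cc2)C=C[C@@H]1O | intermediate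
20 | 14-[(2S,3S,6R)-3-hydroxy-2-methyl-1-tosylpiperidin-6-yl]-2-{10-[(2S,3S,6R)-3-hydroxy-2-methyl-1-tosylpiperidin-6-yl]decyl}tetradecane-1,3-diol | C[C@@H]1N(S(=O)(=O)c2ccc(C)cc2)[C@H](CCCCCCCCCCCC(O)C(CO)CCCCCCCCCC[C@@H]2CC[C@H](O)[C@H](C)N2S(=O)(=O)c2ccc(C)cc2)CC[C@@H]1O | intermediate
21 | 14-[(2S,3S,6R)-3-hydroxy-2-methylpiperidin-6-yl]-2-{10-[(2S,3S,6R)-3-hydroxy-2-methylpiperidin-6-yl]decyl}tetradecane-1,3-diol (not isolated) | C[C@@H]1N[C@H](CCCCCCCCCCCC(O)C(CO)CCCCCCCCCC[C@@H]2CC[C@H](O)[C@H](C)N2)CC[C@@H]1O | intermediate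
22 | 14-[(2S,3S,6R)-1-(tert-butoxycarbonyl)-3-hydroxy-2-methylpiperidin-6-yl]-2-{10-[(2S,3S,6R)-1-(tert-butoxycarbonyl)-3-hydroxy-2-methylpiperidin-6-yl]decyl}tetradecane-1,3-diol | C[C@@H]1N(C(=O)OC(C)(C)C)[C@H](CCCCCCCCCCCC(O)C(CO)CCCCCCCCCC[C@@H]2CC[C@H](O)[C@H](C)N2C(=O)OC(C)(C)C)CC[C@@H]1O | intermediate
23 | 14-[(2S,3S,6R)-1-(tert-butoxycarbonyl)-3-hydroxy-2-methylpiperidin-6-yl]-2-{10-[(2S,3S,6R)-1-(tert-butoxycarbonyl)-3-hydroxy-2-methylpiperidin-6-yl]decyl}-3-hydroxytetradecanal (not isolated) | C[C@@H]1N(C(=O)OC(C)(C)C)[C@H](CCCCCCCCCCCC(O)C(C=O)CCCCCCCCCC[C@@H]2CC[C@H](O)[C@H](C)N2C(=O)OC(C)(C)C)CC[C@@H]1O | intermediate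
24 | (E)-14-[(2S,3S,6R)-1-(tert-butoxycarbonyl)-3-hydroxy-2-methylpiperidin-6-yl]-2-{10-[(2S,3S,6R)-1-(tert-butoxycarbonyl)-3-hydroxy-2-methylpiperidin-6-yl]decyl}tetradec-2-enal | C[C@@H]1N(C(=O)OC(C)(C)C)[C@H](CCCCCCCCCCC/C=C(/C=O)CCCCCCCCCC[C@@H]2CC[C@H](O)[C@H](C)N2C(=O)OC(C)(C)C)CC[C@@H]1O | intermediate
25 | (E)-14-[(2S,3S,6R)-3-hydroxy-2-methylpiperidin-6-yl]-2-{10-[(2S,3S,6R)-3-hydroxy-2-methylpiperidin-6-yl]decyl}tetradec-2-enal, all-cis rings (CNP0177491.1) | C[C@@H]1N[C@H](CCCCCCCCCCC/C=C(/C=O)CCCCCCCCCC[C@@H]2CC[C@H](O)[C@H](C)N2)CC[C@@H]1O | target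

**Totals and risks**

Total step count: 15. Longest linear sequence: 15 steps from furan (the route is linear; step 7 joins two molecules of the same intermediate).

Steps most likely to fail:

1. Step 10 (silane reduction at C6). Hydride may be delivered with poor facial selectivity to the iminium ion, or the iminium ion may lose a proton from the tether instead of being reduced. The fallback sets out from 17 and sets C6 by heterogeneous hydrogenation instead of ionic hydride delivery. Acid-catalysed dehydration (camphorsulfonic acid cat., toluene, molecular sieves, 60 °C) converts both hemiaminals into the bis(exocyclic ene-sulfonamide) dienone F1. Hydrogenation (H2, Pd/C, EtOAc) saturates the exocyclic and ring alkenes from the face opposite the pseudoaxial C2 methyl and should give the 2,6-cis bis(1-tosylpiperidin-3-one) F2. Reduction with NaBH4 (MeOH, −40 °C), by axial attack anti to the two axial substituents, returns to the route at 20.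

2. Step 9 (double ring expansion). One terminus may be oxidised incompletely or over-oxidised, the cis-enedione may isomerise to the trans isomer before it closes, or the acidic by-product may degrade the hemiaminal. The fallback sets out from 15 and separates oxidation from ring closure. Clauson-Kaas-type oxidation (Br2, MeOH, Na2CO3, −40 °C) gives the isolable bis(2,5-dimethoxy-2,5-dihydrofuran) F3 as an acetal mixture. Dilute aqueous acid (aq. TFA, THF, 0 °C) then unmasks both cis-enediones under conditions where they close at once, returning to the route at 17.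

3. Step 8 (borane reduction and hydroboration). Borane may add to the furan rings, add incompletely to the hindered trisubstituted alkene, or be consumed by the sulfonamide N–H bonds. The fallback sets out from 12 and bypasses the enal. L-Proline-catalysed direct aldol addition (DMF, 4 °C) joins two molecules to the anti β-hydroxy aldehyde F4, which is reduced in the same flask (NaBH4, MeOH, 0 °C). This returns to the route at 15, as a single stereoisomer at the two transient centres, which is immaterial.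

**Further compounds**

F1 | step 10 | bis(exocyclic ene-sulfonamide) dienone: each ring of 17 dehydrated to C6=CH(tether), alkene geometry not defined, (2S) at both C2 | C[C@@H]1N(S(=O)(=O)c2ccc(C)cc2)C(=CCCCCCCCCCCC(O)C(CO)CCCCCCCCCC=C2C=CC(=O)[C@H](C)N2S(=O)(=O)c2ccc(C)cc2)C=CC1=O
F2 | step 10 | 14-[(2S,6R)-2-methyl-3-oxo-1-tosylpiperidin-6-yl]-2-{10-[(2S,6R)-2-methyl-3-oxo-1-tosylpiperidin-6-yl]decyl}tetradecane-1,3-diol | C[C@@H]1N(S(=O)(=O)c2ccc(C)cc2)[C@H](CCCCCCCCCCCC(O)C(CO)CCCCCCCCCC[C@@H]2CCC(=O)[C@H](C)N2S(=O)(=O)c2ccc(C)cc2)CCC1=O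
F3 | step 9 | bis(2,5-dimethoxy-2,5-dihydrofuran) from 15, acetal carbons as a mixture of configurations | C[C@H](NS(=O)(=O)c1ccc(C)cc1)C1(OC)C=CC(OC)(CCCCCCCCCCCC(O)C(CO)CCCCCCCCCCC2(OC)C=CC(OC)([C@H](C)NS(=O)(=O)c3ccc(C)cc3)O2)O1
F4 | step 8 | (2S,3S)-3-hydroxy-14-{5-[(1S)-1-(tosylamino)ethyl]furan-2-yl}-2-(10-{5-[(1S)-1-(tosylamino)ethyl]furan-2-yl}decyl)tetradecanal | C[C@H](NS(=O)(=O)c1ccc(C)cc1)c1ccc(CCCCCCCCCCC[C@H](O)[C@@H](C=O)CCCCCCCCCCc2ccc([C@H](C)NS(=O)(=O)c3ccc(C)cc3)o2)o1
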